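A direct plan would build the bicyclo[3.1.1]heptane first: the acid chloride of dienoic acid A1 would be dehydrochlorinated to a vinylketene that adds across its own trisubstituted alkene in a crossed [2+2] mode to give cyclobutanone A2. A lactone enolate would then be added to that cyclobutanone to close the seven-membered ring, and the tertiary alkoxide, trapped as xanthate A3, would be reduced away. Its weakest steps would be the ketene cycloaddition (very high dilution, crossed against fused closure, facial bias resting on one silyloxy centre that is erased afterwards), the aldol closure (a strained bridged cyclobutanol in equilibrium with retro-aldol, to be trapped in the same flask) and the radical deoxygenation of the tertiary cyclobutyl xanthate, which would only remove an oxygen that the plan itself had put in.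

Labels: C1 (quaternary, CH2OAng), cyclobutane C2–C3–C8–C7, C4 (C=O), C5=C6, C9 (OAng), C10, C11 (OAc). The route disconnects cyclobutane bond C3–C8 as a retro-1,2-shift, exploiting that the C4 carbonyl flanks C3: the core is read as a norbornene (C8 still on C4) with a bridgehead C4 hydroxyl and an endo C3 mesylate. One aluminium-promoted semipinacol shift contracts bicyclo[2.2.1] to bicyclo[3.1.1], forms the cyclobutane and releases the C4 enone. The norbornene, seven-membered ring already closed, would come from an intramolecular Diels–Alder reaction of a silyloxycyclopentadiene whose stereocentres C1, C8, C9, C11 stem from two catalytic tert-(hydroxy)prenylations. No ketene cycloaddition, cyclobutanone aldol or tertiary deoxygenation remains.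

Key step: step 19

Remark on labels: the methyl groups on C6, C8 and C1 are C12, C13 and C14, the CH2O carbon on C1 is C15; all intermediates keep these labels.
Assumption: the iridium-catalysed tert-(hydroxy)prenylation of a primary alcohol with isoprene monoxide is taken to give the anti adduct (secondary OH and CH2OH anti in the zigzag drawn through the vinyl group) under catalyst control, as known for this reaction class; both couplings then need the same ligand antipode.

Step 1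
Reactants: 1 3-(benzyloxy)propan-1-ol; 2 2-methyl-2-vinyloxirane (isoprene monoxide, racemic)
Product: 3 (2R,3R)-5-(benzyloxy)-2-ethenyl-2-methylpentane-1,3-diol
Conditions: 2 (3 equiv), [Ir(cod)Cl]2 (2.5 mol%), Tol-BINAP (5 mol%, antipode chosen for the (2R,3R) product), 4-cyano-3-nitrobenzoic acid (10 mol%), allyl acetate (10 mol%), K3PO4 (5 mol%), THF, 60 °C
Reagents that add atoms: none
Why: Redox-triggered iridium-catalysed carbonyl tert-(hydroxy)prenylation, in which dehydrogenation of the alcohol gives the aldehyde and an iridium hydride that converts the vinyl epoxide into a π-allyliridium species, which adds through a closed chair transition state and so sets the C11 carbinol and the C1 quaternary centre (CH2OH, the later C2, anti to OH) under catalyst control.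

Step 2
Reactants: 3 (2R,3R)-5-(benzyloxy)-2-ethenyl-2-methylpentane-1,3-diol
Product: 4 (4R,5R)-4-[2-(benzyloxy)ethyl]-5-ethenyl-2,2,5-trimethyl-1,3-dioxane
Conditions: Me2C(OMe)2, PPTS (cat.), CH2Cl2, rt
Reagents that add atoms: 2,2-dimethoxypropane, COC(C)(C)OC
Why: Acid-catalysed transacetalisation closes the six-membered acetonide over the 1,3-diol and masks the C11 hydroxyl together with the hydroxymethyl arm that will become C2.

Step 3
Reactants: 4 (4R,5R)-4-[2-(benzyloxy)ethyl]-5-ethenyl-2,2,5-trimethyl-1,3-dioxane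
Product: 6 [(4R,5R)-4-[2-(benzyloxy)ethyl]-2,2,5-trimethyl-1,3-dioxan-5-yl]methanol, via aldehyde 5 (not isolated)
Conditions: O3, CH2Cl2–MeOH (4:1), −78 °C; then NaBH4, −78 °C → rt
Reagents that add atoms: ozone, [O-][O+]=O
Why: Ozonolysis with reductive work-up turns the vinyl group, the only alkene present, into the C15 hydroxymethyl group, which stays distinct from the acetonide-bound arm so that the C1 configuration is kept.

Step 4
Reactants: 6 [(4R,5R)-4-[2-(benzyloxy)ethyl]-2,2,5-trimethyl-1,3-dioxan-5-yl]methanol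
Product: 7 {[(4R,5S)-4-[2-(benzyloxy)ethyl]-2,2,5-trimethyl-1,3-dioxan-5-yl]methoxy}(tert-butyl)diphenylsilane
Conditions: TBDPSCl, imidazole, DMF, rt
Reagents that add atoms: tert-butyl(chloro)diphenylsilane, CC(C)(C)[Si](Cl)(c1ccccc1)c1ccccc1
Why: Standard silylation of the neopentyl primary alcohol gives an acid-stable ether at C15 that should last until step 20.

Step 5
Reactants: 7 {[(4R,5S)-4-[2-(benzyloxy)ethyl]-2,2,5-trimethyl-1,3-dioxan-5-yl]methoxy}(tert-butyl)diphenylsilane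
Product: 8 2-[(4R,5S)-5-{[tert-butyl(diphenyl)silyl]oxymethyl}-2,2,5-trimethyl-1,3-dioxan-4-yl]ethan-1-ol
Conditions: H2 (1 atm), 10% Pd/C, EtOAc, rt
Reagents that add atoms: none
Why: Hydrogenolysis of the benzyl ether frees the C9 primary alcohol at a stage where no alkene is present and the acetonide and silyl ether are inert.

Step 6
Reactants: 8 2-[(4R,5S)-5-{[tert-butyl(diphenyl)silyl]oxymethyl}-2,2,5-trimethyl-1,3-dioxan-4-yl]ethan-1-ol; 2 2-methyl-2-vinyloxirane
Product: 9 (2R,3R)-4-[(4R,5S)-5-{[tert-butyl(diphenyl)silyl]oxymethyl}-2,2,5-trimethyl-1,3-dioxan-4-yl]-2-ethenyl-2-methylbutane-1,3-diol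
Conditions: 2 (3 equiv), [Ir(cod)Cl]2 (2.5 mol%), Tol-BINAP (5 mol%, same antipode as in step 1), 4-cyano-3-nitrobenzoic acid (10 mol%), allyl acetate (10 mol%), K3PO4 (5 mol%), THF, 60 °C
Reagents that add atoms: none
Why: A second catalyst-controlled tert-(hydroxy)prenylation sets the C9 carbinol and the C8 quaternary centre (CH2OH, the later C4, anti to OH), and the same sense of induction as in step 1 gives the anti relationship of the C9 and C11 oxygens.

Step 7
Reactants: 9 (2R,3R)-4-[(4R,5S)-5-{[tert-butyl(diphenyl)silyl]oxymethyl}-2,2,5-trimethyl-1,3-dioxan-4-yl]-2-ethenyl-2-methylbutane-1,3-diol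
Product: 10 (2S,3R)-4-[(4R,5S)-5-{[tert-butyl(diphenyl)silyl]oxymethyl}-2,2,5-trimethyl-1,3-dioxan-4-yl]-2-ethenyl-3-hydroxy-2-methylbutanal
Conditions: TEMPO (10 mol%), PhI(OAc)2 (1.2 equiv), CH2Cl2, rt
Reagents that add atoms: none
Why: Oxoammonium oxidation is selective for the primary over the hindered secondary alcohol, and the aldehyde, having no α-hydrogen, can neither epimerise nor eliminate.

Step 8
Reactants: 10 (2S,3R)-4-[(4R,5S)-5-{[tert-butyl(diphenyl)silyl]oxymethyl}-2,2,5-trimethyl-1,3-dioxan-4-yl]-2-ethenyl-3-hydroxy-2-methylbutanal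
Product: 11 (2S,3R)-3-(tert-butyldimethylsilyloxy)-4-[(4R,5S)-5-{[tert-butyl(diphenyl)silyl]oxymethyl}-2,2,5-trimethyl-1,3-dioxan-4-yl]-2-ethenyl-2-methylbutanal
Conditions: TBSOTf, 2,6-lutidine, CH2Cl2, −78 → 0 °C
Reagents that add atoms: tert-butyldimethylsilyl trifluoromethanesulfonate, CC(C)(C)[Si](C)(C)OS(=O)(=O)C(F)(F)F
Why: Silyl triflate with a hindered base silylates the hindered C9 hydroxyl without touching the non-enolisable aldehyde, and the ether should last until step 20.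

Step 9
Reactants: 11 (2S,3R)-3-(tert-butyldimethylsilyloxy)-4-[(4R,5S)-5-{[tert-butyl(diphenyl)silyl]oxymethyl}-2,2,5-trimethyl-1,3-dioxan-4-yl]-2-ethenyl-2-methylbutanal; 12 (2-methylprop-2-en-1-yl)magnesium chloride
Product: 13 (5R,6R)-6-(tert-butyldimethylsilyloxy)-7-[(4R,5S)-5-{[tert-butyl(diphenyl)silyl]oxymethyl}-2,2,5-trimethyl-1,3-dioxan-4-yl]-5-ethenyl-2,5-dimethylhept-1-en-4-ol (C4 epimers)
Conditions: 12 (1.5 equiv), THF, −78 °C; aq. NH4Cl
Reagents that add atoms: none
Why: Grignard addition to the non-enolisable aldehyde brings in C5, C6 and C12, and the new carbinol centre is of no consequence because it is oxidised in step 11.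

Step 10
Reactants: 13 (5R,6R)-6-(tert-butyldimethylsilyloxy)-7-[(4R,5S)-5-{[tert-butyl(diphenyl)silyl]oxymethyl}-2,2,5-trimethyl-1,3-dioxan-4-yl]-5-ethenyl-2,5-dimethylhept-1-en-4-ol
Product: 14 (2R)-2-[(1R)-1-(tert-butyldimethylsilyloxy)-2-[(4R,5S)-5-{[tert-butyl(diphenyl)silyl]oxymethyl}-2,2,5-trimethyl-1,3-dioxan-4-yl]ethyl]-2,4-dimethylcyclopent-3-en-1-ol (C1 epimers)
Conditions: second-generation Grubbs catalyst (5 mol%), CH2Cl2, 40 °C
Reagents that add atoms: none
Why: Ring-closing metathesis between the vinyl group on C8 and the methallyl alkene forms the C6=C7 bond of the five-membered ring with loss of ethene and leaves C8 untouched.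

Step 11
Reactants: 14 (2R)-2-[(1R)-1-(tert-butyldimethylsilyloxy)-2-[(4R,5S)-5-{[tert-butyl(diphenyl)silyl]oxymethyl}-2,2,5-trimethyl-1,3-dioxan-4-yl]ethyl]-2,4-dimethylcyclopent-3-en-1-ol
Product: 16 (5S)-5-[(1R)-1-(tert-butyldimethylsilyloxy)-2-[(4R,5S)-5-{[tert-butyl(diphenyl)silyl]oxymethyl}-2,2,5-trimethyl-1,3-dioxan-4-yl]ethyl]-3,5-dimethylcyclopent-2-en-1-one, via cyclopent-3-enone 15 (not isolated)
Conditions: Dess–Martin periodinane, NaHCO3, CH2Cl2, 0 °C → rt; then DBU (0.2 equiv), rt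
Reagents that add atoms: none
Why: Dess–Martin oxidation gives the C4 ketone and base then moves the double bond into conjugation, which cannot affect the quaternary C8.

Step 12
Reactants: 16 (5S)-5-[(1R)-1-(tert-butyldimethylsilyloxy)-2-[(4R,5S)-5-{[tert-butyl(diphenyl)silyl]oxymethyl}-2,2,5-trimethyl-1,3-dioxan-4-yl]ethyl]-3,5-dimethylcyclopent-2-en-1-one
Product: 17 (5S)-5-[(1R,3R,4S)-1-(tert-butyldimethylsilyloxy)-4-{[tert-butyl(diphenyl)silyl]oxymethyl}-3,5-dihydroxy-4-methylpentyl]-3,5-dimethylcyclopent-2-en-1-one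
Conditions: PPTS (0.3 equiv), MeOH, rt
Reagents that add atoms: none
Why: Mild acid methanolysis removes the 1,3-dioxane acetonide while the hindered secondary TBS ether and the TBDPS ether should survive.

Step 13
Reactants: 17 (5S)-5-[(1R,3R,4S)-1-(tert-butyldimethylsilyloxy)-4-{[tert-butyl(diphenyl)silyl]oxymethyl}-3,5-dihydroxy-4-methylpentyl]-3,5-dimethylcyclopent-2-en-1-one
Product: 18 (2S,3R,5R)-5-(tert-butyldimethylsilyloxy)-2-{[tert-butyl(diphenyl)silyl]oxymethyl}-5-[(1S)-1,4-dimethyl-2-oxocyclopent-3-en-1-yl]-3-hydroxy-2-methylpentanal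
Conditions: TEMPO (10 mol%), PhI(OAc)2 (1.2 equiv), CH2Cl2, rt
Reagents that add atoms: none
Why: The same oxoammonium oxidation takes the primary C2 alcohol in the presence of the secondary C11 alcohol and gives an aldehyde on quaternary C1 that cannot epimerise.

Step 14
Reactants: 18 (2S,3R,5R)-5-(tert-butyldimethylsilyloxy)-2-{[tert-butyl(diphenyl)silyl]oxymethyl}-5-[(1S)-1,4-dimethyl-2-oxocyclopent-3-en-1-yl]-3-hydroxy-2-methylpentanal
Product: 19 (2S,3R,5R)-5-(tert-butyldimethylsilyloxy)-1-[tert-butyl(diphenyl)silyloxy]-5-[(1S)-1,4-dimethyl-2-oxocyclopent-3-en-1-yl]-2-formyl-2-methylpentan-3-yl acetate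
Conditions: Ac2O, pyridine, DMAP (cat.), CH2Cl2, 0 °C → rt
Reagents that add atoms: acetic anhydride, CC(=O)OC(C)=O
Why: DMAP-catalysed acetylation installs the C11 acetate of the target, and the β-acetoxy aldehyde cannot eliminate because C1 is quaternary.

Step 15
Reactants: 19 (2S,3R,5R)-5-(tert-butyldimethylsilyloxy)-1-[tert-butyl(diphenyl)silyloxy]-5-[(1S)-1,4-dimethyl-2-oxocyclopent-3-en-1-yl]-2-formyl-2-methylpentan-3-yl acetate; 20 2-(dichloromethyl)-4,4,5,5-tetramethyl-1,3,2-dioxaborolane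
Product: 21 (1E,3S,4R,6R)-6-(tert-butyldimethylsilyloxy)-3-{[tert-butyl(diphenyl)silyl]oxymethyl}-6-[(1S)-1,4-dimethyl-2-oxocyclopent-3-en-1-yl]-3-methyl-1-(4,4,5,5-tetramethyl-1,3,2-dioxaborolan-2-yl)hex-1-en-4-yl acetate
Conditions: CrCl2 (8 equiv), LiI (4 equiv), 20 (2 equiv), THF, rt
Reagents that add atoms: none
Why: Takai–Utimoto-type olefination through a gem-dichromium species converts the aldehyde, but not the enone or the acetate, into the (E)-alkenylboronate, which supplies C3 and a boron group that first activates the dienophile and later becomes the leaving group.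

Step 16
Reactants: 21 (1E,3S,4R,6R)-6-(tert-butyldimethylsilyloxy)-3-{[tert-butyl(diphenyl)silyl]oxymethyl}-6-[(1S)-1,4-dimethyl-2-oxocyclopent-3-en-1-yl]-3-methyl-1-(4,4,5,5-tetramethyl-1,3,2-dioxaborolan-2-yl)hex-1-en-4-yl acetate
Product: 23 norbornene cycloadduct (bridgehead C4–OSiMe3; C3–B(pin) endo; C1 exo on C2; C5=C6; C8–CH3 syn to C5=C6; seven-membered ring C7–C8–C9–C10–C11–C1–C2 closed), via silyl dienol ether 22 (not isolated)
Conditions: TMSOTf (1.5 equiv), Et3N (3 equiv), CH2Cl2, 0 °C; pentane extraction; then PhMe (0.01 M), BHT, 150 °C (sealed tube)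
Reagents that add atoms: trimethylsilyl trifluoromethanesulfonate, C[Si](C)(C)OS(=O)(=O)C(F)(F)F
Why: γ-Enolisation and silylation give the 5,5-disubstituted 2-silyloxycyclopentadiene (no hydrogen shift is possible at C8, and any exocyclic dienol ether isomer should equilibrate into it), and its intramolecular Diels–Alder reaction closes the seven-membered ring, the tether forcing attack on the diene face syn to C9 with C1 exo, the (E)-geometry placing boron endo at C3 and the electron-rich terminus C7 bonding to the boron-remote carbon C2, so that C2, C3, C4 and C7 are all set from C8.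

Step 17
Reactants: 23 norbornene cycloadduct (bridgehead C4–OSiMe3; C3–B(pin) endo)
Product: 25 C3,C4-diol (C3–OH endo; bridgehead C4–OH; C9–OTBS; C11–OAc; C15–OTBDPS), via alcohol 24 (not isolated)
Conditions: NaBO3·4H2O (5 equiv), THF–H2O (1:1), rt; then citric acid, MeOH, rt
Reagents that add atoms: sodium perborate, [Na+].[O-]OB=O
Why: Perborate oxidises the C–B bond with retention to the endo C3 alcohol without hydrolysing the acetate, and mild acid then removes the labile bridgehead trimethylsilyl ether while the TBS and TBDPS ethers stay.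

Step 18
Reactants: 25 C3,C4-diol (C3–OH endo; bridgehead C4–OH)
Product: 26 C3 endo mesylate (bridgehead C4–OH free; C9–OTBS; C11–OAc; C15–OTBDPS)
Conditions: MsCl, Et3N, CH2Cl2, −20 → 0 °C
Reagents that add atoms: methanesulfonyl chloride, CS(=O)(=O)Cl
Why: Sulfene-mediated mesylation takes only the secondary endo hydroxyl, since the tertiary bridgehead hydroxyl is inert under these conditions.

Step 19
Reactants: 26 C3 endo mesylate (bridgehead C4–OH free)
Product: 28 tricyclic enone (C4 ketone; C5=C6; cyclobutane C2–C3–C8–C7; C9–OTBS; C11–OAc; C15–OTBDPS; (1S,2S,3R,7R,8R,9R,11R) in the C-labels), via aluminium alkoxide 27 (not isolated)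
Conditions: Et3Al (3 equiv), CH2Cl2, −78 → 0 °C; aq. potassium sodium tartrate
Reagents that add atoms: none
Why: Proposed new method: Et3Al deprotonates the bridgehead hydroxyl (loss of ethane) to an aluminium alkoxide whose metal also activates the neighbouring mesylate, and the C4–C8 bond, the only bond antiperiplanar to the endo C3–O bond (the C4–C5 vinyl bond is gauche), migrates to C3 while C4 becomes the carbonyl, a concerted semipinacol 1,2-shift that runs the Wagner–Meerwein bornyl-to-pinyl change against ring strain and is paid for by C=O formation, enone conjugation and loss of mesylate. The closest known reactions are the stereospecific organoaluminium-promoted semipinacol rearrangement of β-mesyloxy alcohols and the bridgehead-oxygen-driven pinacol-type shifts of Diels–Alder adducts of 1-oxygenated cyclohexadienes, whereas a contraction of bicyclo[2.2.1] to bicyclo[3.1.1] has not been shown. The cyclobutane C2–C3–C8–C7, and with it the six-membered ring C3–C4–C5–C6–C7–C8, is closed by this suprafacial 1,2-alkyl shift, formally a 3-exo-tet displacement at C3 by the C4–C8 σ-bond that contracts the five-membered ring C2–C3–C4–C8–C7. C3 is the only stereocentre formed and is fixed by backside entry of C8, which the ring system holds on the exo face, while C8 migrates with retention and C1, C2, C7, C9 and C11 are untouched. The step needs migration of C8 and not of C5 and no free cation, which the endo mesylate inherited from the (E)-dienophile, the lack of any antiperiplanar hydrogen (the C2 hydrogen is syn) and the non-ionising low-temperature conditions should secure.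

Step 20
Reactants: 28 tricyclic enone (C9–OTBS; C11–OAc; C15–OTBDPS)
Product: 29 9,15-diol (C4 ketone; C5=C6; C11–OAc; (1S,2S,3R,7R,8R,9R,11R) in the C-labels)
Conditions: HF·pyridine, pyridine, THF, 0 → 40 °C
Reagents that add atoms: none
Why: Buffered acidic fluoride removes both silyl ethers without the base-induced acetyl migration that a basic fluoride source could cause.

Step 21
Reactants: 29 9,15-diol (C11–OAc); 30 angelic acid ((2Z)-2-methylbut-2-enoic acid)
Product: 32 CNP0364726.1 (target), via mixed anhydride 31 (not isolated)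
Conditions: 30 (6 equiv), 2,4,6-trichlorobenzoyl chloride (6 equiv), Et3N (12 equiv), PhMe, rt; then 29, 80 °C
Reagents that add atoms: none
Why: Yamaguchi-type mixed-anhydride esterification without DMAP acylates the primary C15 and the hindered C9 hydroxyl at the angeloyl carbonyl with retention of the (Z)-geometry, the primary hydroxyl reacting first and the C9 hydroxyl being trans-1,3 to the acetate, so that acetyl migration should not intervene.

## Compound list

1 | 3-(benzyloxy)propan-1-ol | OCCCOCc1ccccc1 | starting material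
2 | 2-methyl-2-vinyloxirane (isoprene monoxide, racemic) | CC1(C=C)CO1 | starting material
3 | (2R,3R)-5-(benzyloxy)-2-ethenyl-2-methylpentane-1,3-diol | C=C[C@](C)(CO)[C@H](O)CCOCc1ccccc1 | intermediate
4 | (4R,5R)-4-[2-(benzyloxy)ethyl]-5-ethenyl-2,2,5-trimethyl-1,3-dioxane | C=C[C@]1(C)COC(C)(C)O[C@@H]1CCOCc2ccccc2 | intermediate
5 | (4R,5R)-4-[2-(benzyloxy)ethyl]-2,2,5-trimethyl-1,3-dioxane-5-carbaldehyde | O=C[C@]1(C)COC(C)(C)O[C@@H]1CCOCc2ccccc2 | intermediate
6 | [(4R,5R)-4-[2-(benzyloxy)ethyl]-2,2,5-trimethyl-1,3-dioxan-5-yl]methanol | OC[C@]1(C)COC(C)(C)O[C@@H]1CCOCc2ccccc2 | intermediate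
7 | {[(4R,5S)-4-[2-(benzyloxy)ethyl]-2,2,5-trimethyl-1,3-dioxan-5-yl]methoxy}(tert-butyl)diphenylsilane | CC(C)(C)[Si](c1ccccc1)(c2ccccc2)OC[C@]3(C)COC(C)(C)O[C@@H]3CCOCc4ccccc4 | intermediate
8 | 2-[(4R,5S)-5-{[tert-butyl(diphenyl)silyl]oxymethyl}-2,2,5-trimethyl-1,3-dioxan-4-yl]ethan-1-ol | CC(C)(C)[Si](c1ccccc1)(c2ccccc2)OC[C@]3(C)COC(C)(C)O[C@@H]3CCO | intermediate
9 | (2R,3R)-4-[(4R,5S)-5-{[tert-butyl(diphenyl)silyl]oxymethyl}-2,2,5-trimethyl-1,3-dioxan-4-yl]-2-ethenyl-2-methylbutane-1,3-diol | C=C[C@](C)(CO)[C@H](O)C[C@H]1OC(C)(C)OC[C@@]1(C)CO[Si](c2ccccc2)(c3ccccc3)C(C)(C)C | intermediate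
10 | (2S,3R)-4-[(4R,5S)-5-{[tert-butyl(diphenyl)silyl]oxymethyl}-2,2,5-trimethyl-1,3-dioxan-4-yl]-2-ethenyl-3-hydroxy-2-methylbutanal | C=C[C@](C)(C=O)[C@H](O)C[C@H]1OC(C)(C)OC[C@@]1(C)CO[Si](c2ccccc2)(c3ccccc3)C(C)(C)C | intermediate
11 | (2S,3R)-3-(tert-butyldimethylsilyloxy)-4-[(4R,5S)-5-{[tert-butyl(diphenyl)silyl]oxymethyl}-2,2,5-trimethyl-1,3-dioxan-4-yl]-2-ethenyl-2-methylbutanal | C=C[C@](C)(C=O)[C@H](O[Si](C)(C)C(C)(C)C)C[C@H]1OC(C)(C)OC[C@@]1(C)CO[Si](c2ccccc2)(c3ccccc3)C(C)(C)C | intermediate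
12 | (2-methylprop-2-en-1-yl)magnesium chloride | C=C(C)C[Mg]Cl | starting material
13 | (5R,6R)-6-(tert-butyldimethylsilyloxy)-7-[(4R,5S)-5-{[tert-butyl(diphenyl)silyl]oxymethyl}-2,2,5-trimethyl-1,3-dioxan-4-yl]-5-ethenyl-2,5-dimethylhept-1-en-4-ol (C4 epimers) | C=C[C@](C)(C(O)CC(C)=C)[C@H](O[Si](C)(C)C(C)(C)C)C[C@H]1OC(C)(C)OC[C@@]1(C)CO[Si](c2ccccc2)(c3ccccc3)C(C)(C)C | intermediate
14 | (2R)-2-[(1R)-1-(tert-butyldimethylsilyloxy)-2-[(4R,5S)-5-{[tert-butyl(diphenyl)silyl]oxymethyl}-2,2,5-trimethyl-1,3-dioxan-4-yl]ethyl]-2,4-dimethylcyclopent-3-en-1-ol (C1 epimers) | CC1=C[C@](C)(C(O)C1)[C@H](O[Si](C)(C)C(C)(C)C)C[C@H]2OC(C)(C)OC[C@@]2(C)CO[Si](c3ccccc3)(c4ccccc4)C(C)(C)C | intermediate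
15 | (2S)-2-[(1R)-1-(tert-butyldimethylsilyloxy)-2-[(4R,5S)-5-{[tert-butyl(diphenyl)silyl]oxymethyl}-2,2,5-trimethyl-1,3-dioxan-4-yl]ethyl]-2,4-dimethylcyclopent-3-en-1-one | CC1=C[C@](C)(C(=O)C1)[C@H](O[Si](C)(C)C(C)(C)C)C[C@H]2OC(C)(C)OC[C@@]2(C)CO[Si](c3ccccc3)(c4ccccc4)C(C)(C)C | intermediate
16 | (5S)-5-[(1R)-1-(tert-butyldimethylsilyloxy)-2-[(4R,5S)-5-{[tert-butyl(diphenyl)silyl]oxymethyl}-2,2,5-trimethyl-1,3-dioxan-4-yl]ethyl]-3,5-dimethylcyclopent-2-en-1-one | CC1=CC(=O)[C@@](C)(C1)[C@H](O[Si](C)(C)C(C)(C)C)C[C@H]2OC(C)(C)OC[C@@]2(C)CO[Si](c3ccccc3)(c4ccccc4)C(C)(C)C | intermediate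
17 | (5S)-5-[(1R,3R,4S)-1-(tert-butyldimethylsilyloxy)-4-{[tert-butyl(diphenyl)silyl]oxymethyl}-3,5-dihydroxy-4-methylpentyl]-3,5-dimethylcyclopent-2-en-1-one | CC1=CC(=O)[C@@](C)(C1)[C@H](O[Si](C)(C)C(C)(C)C)C[C@@H](O)[C@@](C)(CO)CO[Si](c2ccccc2)(c3ccccc3)C(C)(C)C | intermediate
18 | (2S,3R,5R)-5-(tert-butyldimethylsilyloxy)-2-{[tert-butyl(diphenyl)silyl]oxymethyl}-5-[(1S)-1,4-dimethyl-2-oxocyclopent-3-en-1-yl]-3-hydroxy-2-methylpentanal | CC1=CC(=O)[C@@](C)(C1)[C@H](O[Si](C)(C)C(C)(C)C)C[C@@H](O)[C@@](C)(C=O)CO[Si](c2ccccc2)(c3ccccc3)C(C)(C)C | intermediate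
19 | (2S,3R,5R)-5-(tert-butyldimethylsilyloxy)-1-[tert-butyl(diphenyl)silyloxy]-5-[(1S)-1,4-dimethyl-2-oxocyclopent-3-en-1-yl]-2-formyl-2-methylpentan-3-yl acetate | CC1=CC(=O)[C@@](C)(C1)[C@H](O[Si](C)(C)C(C)(C)C)C[C@@H](OC(C)=O)[C@@](C)(C=O)CO[Si](c2ccccc2)(c3ccccc3)C(C)(C)C | intermediate
20 | 2-(dichloromethyl)-4,4,5,5-tetramethyl-1,3,2-dioxaborolane | ClC(Cl)B1OC(C)(C)C(C)(C)O1 | starting material
21 | (1E,3S,4R,6R)-6-(tert-butyldimethylsilyloxy)-3-{[tert-butyl(diphenyl)silyl]oxymethyl}-6-[(1S)-1,4-dimethyl-2-oxocyclopent-3-en-1-yl]-3-methyl-1-(4,4,5,5-tetramethyl-1,3,2-dioxaborolan-2-yl)hex-1-en-4-yl acetate | CC1=CC(=O)[C@@](C)(C1)[C@H](O[Si](C)(C)C(C)(C)C)C[C@@H](OC(C)=O)[C@@](C)(/C=C/B2OC(C)(C)C(C)(C)O2)CO[Si](c3ccccc3)(c4ccccc4)C(C)(C)C | intermediate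
22 | trimethylsilyl dienol ether of 21 (2-silyloxycyclopentadiene: C4–OSiMe3, C4=C5, C6=C7, sp3 C8) | CC1=C[C@](C)(C(O[Si](C)(C)C)=C1)[C@H](O[Si](C)(C)C(C)(C)C)C[C@@H](OC(C)=O)[C@@](C)(/C=C/B2OC(C)(C)C(C)(C)O2)CO[Si](c3ccccc3)(c4ccccc4)C(C)(C)C | intermediate
23 | norbornene cycloadduct (bridgeheads C4 and C7; C4–OSiMe3; C3–B(pin) endo; C1 exo on C2; C5=C6–CH3; C8–CH3 syn to C5=C6; seven-membered ring C7–C8–C9(OTBS)–C10–C11(OAc)–C1(CH3)(CH2OTBDPS)–C2) | CC1=C[C@]2(O[Si](C)(C)C)[C@H](B3OC(C)(C)C(C)(C)O3)[C@@H]4[C@H]1[C@@]2(C)[C@H](O[Si](C)(C)C(C)(C)C)C[C@@H](OC(C)=O)[C@]4(C)CO[Si](c5ccccc5)(c6ccccc6)C(C)(C)C | intermediate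
24 | endo C3 alcohol of 23 (C4–OSiMe3 retained) | CC1=C[C@]2(O[Si](C)(C)C)[C@H](O)[C@@H]3[C@H]1[C@@]2(C)[C@H](O[Si](C)(C)C(C)(C)C)C[C@@H](OC(C)=O)[C@]3(C)CO[Si](c4ccccc4)(c5ccccc5)C(C)(C)C | intermediate
25 | C3,C4-diol (C3–OH endo; bridgehead C4–OH; C9–OTBS; C11–OAc; C15–OTBDPS) | CC1=C[C@]2(O)[C@H](O)[C@@H]3[C@H]1[C@@]2(C)[C@H](O[Si](C)(C)C(C)(C)C)C[C@@H](OC(C)=O)[C@]3(C)CO[Si](c4ccccc4)(c5ccccc5)C(C)(C)C | intermediate
26 | C3 endo mesylate (bridgehead C4–OH free; C9–OTBS; C11–OAc; C15–OTBDPS) | CC1=C[C@]2(O)[C@H](OS(C)(=O)=O)[C@@H]3[C@H]1[C@@]2(C)[C@H](O[Si](C)(C)C(C)(C)C)C[C@@H](OC(C)=O)[C@]3(C)CO[Si](c4ccccc4)(c5ccccc5)C(C)(C)C | intermediate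
27 | diethylaluminium C4-alkoxide of 26 | CC1=C[C@]2(O[Al](CC)CC)[C@H](OS(C)(=O)=O)[C@@H]3[C@H]1[C@@]2(C)[C@H](O[Si](C)(C)C(C)(C)C)C[C@@H](OC(C)=O)[C@]3(C)CO[Si](c4ccccc4)(c5ccccc5)C(C)(C)C | intermediate
28 | tricyclic enone (C4 ketone; C5=C6; cyclobutane C2–C3–C8–C7; C9–OTBS; C11–OAc; C15–OTBDPS; (1S,2S,3R,7R,8R,9R,11R) in the C-labels) | CC1=CC(=O)[C@@H]2[C@@H]3[C@H]1[C@@]2(C)[C@H](O[Si](C)(C)C(C)(C)C)C[C@@H](OC(C)=O)[C@]3(C)CO[Si](c4ccccc4)(c5ccccc5)C(C)(C)C | intermediate
29 | 9,15-diol (C4 ketone; C5=C6; C11–OAc; (1S,2S,3R,7R,8R,9R,11R) in the C-labels) | CC1=CC(=O)[C@@H]2[C@@H]3[C@H]1[C@@]2(C)[C@H](O)C[C@@H](OC(C)=O)[C@]3(C)CO | intermediate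
30 | angelic acid, (2Z)-2-methylbut-2-enoic acid | C/C=C(/C)C(=O)O | starting material
31 | angelic 2,4,6-trichlorobenzoic anhydride | C/C=C(/C)C(=O)OC(=O)c1c(Cl)cc(Cl)cc1Cl | intermediate
32 | CNP0364726.1, (1S,2S,3R,7R,8R,9R,11R) in the C-labels | C/C=C(/C)C(=O)OC[C@]1(C)[C@@H]2[C@H]3C(=O)C=C(C)[C@@H]2[C@@]3(C)[C@H](OC(=O)/C(C)=C\C)C[C@H]1OC(C)=O | target

Total step count: 21. Longest linear sequence: 21 steps (from 1; 2, 12, 20 and 30 are bought).

Steps most likely to fail:

1. Step 19 (proposed new method). The mesylate may ionise before the C4–C8 bond moves, so that the C4–C5 vinyl bond migrates instead, or the contraction may not start because it is uphill in ring strain. The fallback uses known reaction types and sets out from boronate 23. Lithiated methoxyamine (MeONH2, n-BuLi, THF, −78 → 60 °C) should replace boron by NH2 with retention and, with excess amide and an acidic work-up, also cleave the acetate and the trimethylsilyl ether, giving the endo-3-amino-4,11-diol F1. Nitrosation (NaNO2, aq. AcOH, 0 °C) would expel nitrogen with migration of the antiperiplanar C4–C8 bond, a Tiffeneau–Demjanov-type ring contraction, to the 11-hydroxy enone F2. Acetylation (Ac2O, pyridine, DMAP) would return to 28.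

2. Step 16. The boronate activates the dienophile only weakly, so the cycloaddition may be slow enough for desilylation of the dienol ether or for bonding at the wrong diene terminus to compete. The fallback sets out from aldehyde 19. Condensation with nitromethane (NH4OAc, AcOH, 80 °C) would give the (E)-nitroalkene F3, and silylation as in step 16 the silyl dienol ether F4, which should cyclise at or near room temperature to the endo-nitro cycloadduct F5 with the same regiochemistry. Zinc in acetic acid would reduce the nitro group and cleave the trimethylsilyl ether to the amino alcohol F6, acetate retained. Nitrosation as above would then give 28 directly, so that steps 17–19 are bypassed.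

3. Step 6. Catalyst control may be eroded by mismatch with the resident C1 and C11 centres, or the transient β-alkoxy aldehyde may lose the acetonide oxygen by β-elimination. The fallback sets out from alcohol 8. Dess–Martin oxidation would give aldehyde F7, and allylboration with the (E)-γ,γ-disubstituted allylboronate F8 under chiral phosphoric acid catalysis (TRIP, antipode chosen, PhMe, −30 °C) would proceed through a closed chair transition state with CH2OSiEt3 equatorial, hence anti to the new hydroxyl, to give the silyl ether F9. Selective removal of the primary triethylsilyl group (HF·pyridine, pyridine, THF, 0 °C) would return to 9.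

## Further compounds

F1 | step 19 | endo-3-amino-4,11-diol (norbornene skeleton of 23; C9–OTBS; C15–OTBDPS) | CC1=C[C@]2(O)[C@H](N)[C@@H]3[C@H]1[C@@]2(C)[C@H](O[Si](C)(C)C(C)(C)C)C[C@@H](O)[C@]3(C)CO[Si](c4ccccc4)(c5ccccc5)C(C)(C)C
F2 | step 19 | 11-hydroxy tricyclic enone (C11–OH analogue of 28) | CC1=CC(=O)[C@@H]2[C@@H]3[C@H]1[C@@]2(C)[C@H](O[Si](C)(C)C(C)(C)C)C[C@@H](O)[C@]3(C)CO[Si](c4ccccc4)(c5ccccc5)C(C)(C)C
F3 | step 16 | (E)-nitroalkene from 19 (C2H=C3H–NO2 on C1) | CC1=CC(=O)[C@@](C)(C1)[C@H](O[Si](C)(C)C(C)(C)C)C[C@@H](OC(C)=O)[C@@](C)(/C=C/[N+](=O)[O-])CO[Si](c2ccccc2)(c3ccccc3)C(C)(C)C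
F4 | step 16 | trimethylsilyl dienol ether of F3 | CC1=C[C@](C)(C(O[Si](C)(C)C)=C1)[C@H](O[Si](C)(C)C(C)(C)C)C[C@@H](OC(C)=O)[C@@](C)(/C=C/[N+](=O)[O-])CO[Si](c2ccccc2)(c3ccccc3)C(C)(C)C
F5 | step 16 | endo-3-nitro cycloadduct (bridgehead C4–OSiMe3) | CC1=C[C@]2(O[Si](C)(C)C)[C@H]([N+](=O)[O-])[C@@H]3[C@H]1[C@@]2(C)[C@H](O[Si](C)(C)C(C)(C)C)C[C@@H](OC(C)=O)[C@]3(C)CO[Si](c4ccccc4)(c5ccccc5)C(C)(C)C
F6 | step 16 | endo-3-amino-4-ol (C11–OAc retained) | CC1=C[C@]2(O)[C@H](N)[C@@H]3[C@H]1[C@@]2(C)[C@H](O[Si](C)(C)C(C)(C)C)C[C@@H](OC(C)=O)[C@]3(C)CO[Si](c4ccccc4)(c5ccccc5)C(C)(C)C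
F7 | step 6 | 2-[(4R,5S)-5-{[tert-butyl(diphenyl)silyl]oxymethyl}-2,2,5-trimethyl-1,3-dioxan-4-yl]acetaldehyde | CC(C)(C)[Si](c1ccccc1)(c2ccccc2)OC[C@]3(C)COC(C)(C)O[C@@H]3CC=O
F8 | step 6 | (E)-triethyl{[2-methyl-4-(4,4,5,5-tetramethyl-1,3,2-dioxaborolan-2-yl)but-2-en-1-yl]oxy}silane | CC[Si](CC)(CC)OC/C(C)=C/CB1OC(C)(C)C(C)(C)O1
F9 | step 6 | 1-O-triethylsilyl ether of 9 | C=C[C@](C)(CO[Si](CC)(CC)CC)[C@H](O)C[C@H]1OC(C)(C)OC[C@@]1(C)CO[Si](c2ccccc2)(c3ccccc3)C(C)(C)C
A1 | direct plan | (2E,5S,6E)-3-methyl-5-(triethylsilyloxy)-7-[(2R,4R)-4-(tert-butyldimethylsilyloxy)-5-methyl-6-oxooxan-2-yl]octa-2,6-dienoic acid | OC(=O)/C=C(\C)C[C@H](O[Si](CC)(CC)CC)/C=C(\C)[C@H]1C[C@@H](O[Si](C)(C)C(C)(C)C)C(C)C(=O)O1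
A2 | direct plan | bicyclo[3.1.1]heptan-6-one lactone (cyclobutanone at C2; C4–OSiEt3; C6=CH2) | O=C2[C@H]3[C@@H](O[Si](CC)(CC)CC)CC(=C)[C@@H]2[C@@]3(C)[C@H]1C[C@@H](O[Si](C)(C)C(C)(C)C)C(C)C(=O)O1
A3 | direct plan | bridged lactone S-methyl xanthate (C1–C2 closed; C2–OC(=S)SCH3) | O=C1O[C@@H]2C[C@@H](O[Si](C)(C)C(C)(C)C)[C@@]1(C)[C@]3(OC(=S)SC)[C@H]4[C@@H](O[Si](CC)(CC)CC)CC(=C)[C@@H]3[C@@]24C
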